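The runs stem from a simulated flask for an exercise; scatter was added.

The target in the north-west run keeps rising long after the substrate has left: at 5.00 h substrate stands at 1.9% and target at 4.4%, and at 20.0 h target reads 21.5%.

| setting | north | north-west | beta | zeta | alpha |
|---|---|---|---|---|---|
| substrate | 0.025 M | 0.10 M | 0.050 M | 0.050 M | 0.050 M |
| temperature | 10 °C | 43 °C | 55 °C | −5 °C | 25 °C |
| remark | run made earlier | run made earlier |  |  |  |
| time |  |  | 15 h | 15 h | 15 h |

| run | time / h | target / % | substrate / % |
|---|---|---|---|
| north | 6.00 | 0 | 94.3 |
| north | 20.0 | 0 | 82.6 |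
| north | 30.0 | 0.4 | 76.4 |
| north | 50.0 | 0 | 63.7 |
| north | 60.0 | 0 | 58.6 |
| north | 96.0 | 0.8 | 42.0 |
| north-west | 2.50 | 1.6 | 12.9 |
| north-west | 5.00 | 4.4 | 1.9 |
| north-west | 10.0 | 9.8 | 0 |
| north-west | 15.0 | 16.9 | 0.3 |
| north-west | 20.0 | 21.5 | 0 |

(each reading ± 0.5 percentage points)

- percent here means substrate units held: one side product counts as two
- what is said of target includes crystals
- crystals is a solid; its amount is given per volume of the solution
- steps under discussion: substrate + intermediate B -> side product; intermediate D <-> intermediate E; intermediate B -> target; substrate -> intermediate A; intermediate B <-> intermediate C; intermediate A -> intermediate B; intermediate C -> intermediate D; crystals <-> target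

* the best flask by amount of target, in percent of the substrate charged; "all alike" if 1.5 percentage points covers them all (beta / zeta / alpha / all alike)
* amount of target at the end, in percent of the substrate charged, beta
* amount of target at the end, in percent of the substrate charged, zeta
* amount of target at the end, in percent of the substrate charged, alpha

I read two first-order constants from the runs. For substrate, k_S is ln(charge/left) divided by time: 0.00904 /h in north and 0.819 /h in north-west. For target, the clock k_P is ln(charge/(charge − target)) divided by time, which reads 0.0121 /h in north-west. That is far slower than substrate's loss, so a later stage looks like the rate-limiting step.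

The bench rule doubles a rate every 10 degrees. For beta that means a factor 2.30 on the clock and 34.1% target. But between north and north-west the rule allows 9.85, while substrate shows 90.6, so the rule stops working here. I use that ratio instead, as an apparent activation energy E = 102 kJ/mol, and lend it to the clock.

Beta's clock becomes 0.0498 /h, which gives me 52.6%. Zeta gets 0.0179%. Alpha's clock gives 1.74%, but substrate's lifetime there is 12.6 h of the 15 h, so I expect less.

The forecast names beta: 46% (30% to 62%), zeta 0%, alpha 0.7%; “Beta clearly wins”. My beta figure stands 6.6 percentage points above it.

The flasks give beta as best, with beta at 60.0%, zeta at 0% and alpha at 0.289%.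

    substrate + intermediate B → side product (k = 1.50 /M/h, Ea = 61.0 kJ/mol)
    intermediate D ⇌ intermediate E (K = 0.420, k = 0.0160 /h, Ea = 92.0 kJ/mol, ΔH = −20.0 kJ/mol)
    intermediate B → target (k = 0.0880 /h, Ea = 95.0 kJ/mol)
    substrate → intermediate A (k = 0.0790 /h, Ea = 102 kJ/mol)
    intermediate B ⇌ intermediate C (K = 2.40, k = 0.0430 /h, Ea = 103 kJ/mol, ΔH = −72.0 kJ/mol)
    intermediate A → intermediate B (k = 0.00170 /h, Ea = 108 kJ/mol)
    intermediate C → intermediate D (k = 0.240 /h, Ea = 85.0 kJ/mol)
    crystals ⇌ target, rate k8*(cs8 - [target]) while solid is left; crystals form when [target] > cs8 (solubility = 0.510 mM, k = 1.70 /h)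
    (constants at 25 °C)

Beta has not come to rest at 15.0 h: intermediate A still holds 26.1%. By 150 h beta's target gains 22 points to reach 82.1%, intermediate A is down to 0%, and intermediate D holds 14.7% and intermediate E 2.94%. The clock's curve would say 99.9% there, so it overshoots beta. For alpha at 150 h the same clock gives 16.1%, and the flask holds 13.3%.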